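**Retrosynthetic overview**

1. The C19–O acyl bond is cut to labda-13(16),14-diene-8α,19-diol and (E)-4-acetoxycinnamic acid; C13–C14 to an enol triflate of a C13 methyl ketone and a vinylstannane; C4–C18 to methylation of the C19 ester enolate.
2. The core comes from one three-component radical–polar cascade that makes C2–C3, C4–C5, C9–C10 and O–C8. The partners are an acyclic redox-active ester (C1, C2, C5–C13, C16, C17, C20; four steps from (E,E)-farnesylacetone) and a chiral N-acryloyl oxazolidinone (C3, C4, C19).
3. Enabling feature: the quaternary C4 of ring A carries the oxygenated carbon C19, so C3–C4–C19 is a latent acrylate (radical acceptor at C3, α-carbonyl radical at C4). The methyl-bearing C10 and C8 of rings A and B are the inner carbons of two E-trisubstituted isoprenoid alkenes (C5=C10, C8=C9). C8 and C13 are bridged by C9–C11–C12, so the C13 carbonyl oxygen can close a six-membered ring onto C8.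
4. Ring order: ring A (C4–C5), ring B (C9–C10), then a temporary dihydropyran ring C (enol ether masking 8-OH and the C13 ketone), all in the key step; ring C is opened again in step 8.

Key step: step 6

Remark: locants are labdane locants (C1–C20). The acyl carbon of 10 becomes C19 and the methyl added in step 8 is C18. (5E,9E)-Farnesylacetone, both antipodes of 4-(diphenylmethyl)oxazolidin-2-one and (E)-4-acetoxycinnamic acid are assumed to be commercial.

**Route**

Step 1
Reactants: 1 (5E,9E)-6,10,14-trimethylpentadeca-5,9,13-trien-2-one ((E,E)-farnesylacetone)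
Product: 3 (5E,9E)-13,14-epoxy-6,10,14-trimethylpentadeca-5,9-dien-2-one (racemic), via bromohydrin 2 (not isolated)
Conditions: NBS, THF/H2O, 0 °C; then K2CO3, MeOH, rt
Reagents that add atoms: water, O; N-bromosuccinimide, O=C1CCC(=O)N1Br (its bromine is present in 2 only)
Why: Terminal-selective bromohydrin formation of a polyprenyl chain in aqueous THF (bromonium ion opened by water at the tertiary carbon) followed by base-induced epoxide closure should single out the isopropylidene alkene; the new stereocenter is racemic and is destroyed in step 2.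

Step 2
Reactants: 3 (5E,9E)-13,14-epoxy-6,10,14-trimethylpentadeca-5,9-dien-2-one
Product: 4 (4E,8E)-4,8-dimethyl-12-oxotrideca-4,8-dienal
Conditions: H5IO6, THF/H2O, 0 °C
Reagents that add atoms: none
Why: Periodic acid hydrolyzes the trisubstituted epoxide and cleaves the glycol in the same flask (oxidative glycol cleavage), removing the isopropylidene carbons as acetone and leaving the aldehyde carbon that is later lost as CO2.

Step 3
Reactants: 4 (4E,8E)-4,8-dimethyl-12-oxotrideca-4,8-dienal
Product: 5 (4E,8E)-4,8-dimethyl-12-oxotrideca-4,8-dienoic acid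
Conditions: NaClO2, NaH2PO4, 2-methylbut-2-ene, t-BuOH/H2O, 0 °C to rt
Reagents that add atoms: sodium chlorite, [Na+].[O-]Cl=O
Why: Pinnick oxidation converts the aldehyde into the acid chemoselectively, the hypochlorous acid being scavenged before it can attack the two trisubstituted alkenes.

Step 4
Reactants: 5 (4E,8E)-4,8-dimethyl-12-oxotrideca-4,8-dienoic acid
Product: 6 1,3-dioxoisoindolin-2-yl (4E,8E)-4,8-dimethyl-12-oxotrideca-4,8-dienoate (redox-active ester)
Conditions: N-hydroxyphthalimide, N,N'-diisopropylcarbodiimide, DMAP (cat.), CH2Cl2, rt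
Reagents that add atoms: N-hydroxyphthalimide, O=C1N(O)C(=O)c2ccccc12
Why: Carbodiimide-mediated (Steglich-type) esterification with N-hydroxyphthalimide gives the redox-active ester that releases the primary C2 radical on one-electron reduction.

Step 5
Reactants: 7 (4S)-4-(diphenylmethyl)-1,3-oxazolidin-2-one; 8 acryloyl chloride
Product: 10 (4S)-4-(diphenylmethyl)-3-(prop-2-enoyl)-1,3-oxazolidin-2-one, via bromomagnesium amide 9 (not isolated)
Conditions: MeMgBr, THF, 0 °C; then 8, −78 °C to 0 °C
Reagents that add atoms: none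
Why: N-Acylation of the magnesium amide of the oxazolidinone with the acid chloride is the standard route to N-acryloyl oxazolidinones and avoids base-induced polymerization; the stereocenter is that of 7.

Step 6
Reactants: 6 1,3-dioxoisoindolin-2-yl (4E,8E)-4,8-dimethyl-12-oxotrideca-4,8-dienoate; 10 (4S)-4-(diphenylmethyl)-3-(prop-2-enoyl)-1,3-oxazolidin-2-one
Product: 11 (4S)-4-(diphenylmethyl)-3-(4-epi-8α,13-epoxy-14,15,18-trinorlabd-12-en-19-oyl)-1,3-oxazolidin-2-one: trans-decalin (5α-H, 10β-CH3) with the acyl group 4α (equatorial), 9α-H, 8β-CH3, and a dihydropyran ring O–C8(α) / C13(CH3)=C12–C11–C9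
Conditions: fac-Ir(ppy)3 (ppy = 2-phenylpyridinato, 1 mol %), Mg(ClO4)2 (1.5 equiv), 10 (1.5 equiv), CH2Cl2/MeCN (9:1), 0.02 M, degassed, 450 nm LEDs, −40 °C
Reagents that add atoms: none
Why: Proposed new method: photoexcited fac-Ir(ppy)3 reduces the N-acyloxyphthalimide 6 and loss of CO2 gives the primary C2 radical, which adds to C3 of the Mg-chelated acrylimide 10 (C2–C3); the electrophilic C4 radical then attacks C5 of the E C5=C10 alkene (C4–C5), the tertiary C10 radical attacks C9 of the E C8=C9 alkene, and the tertiary C8 radical is oxidized by the tetravalent iridium formed in the quenching step to a cation that is captured by the C13 carbonyl oxygen and deprotonated at C12 by phthalimide anion, so the process is redox-neutral and catalytic in iridium. The closest known reaction types are the decarboxylative Giese addition of redox-active esters, the Lewis-acid-chelated N-acyloxazolidinone radical addition–trapping sequence, the 6-endo radical bicyclization of isoprenoid polyenes started by α-carbonyl radicals, and radical–polar crossover termination by an internal oxygen nucleophile; what is new is their union in one three-component annulation. Ring A and ring B both close 6-endo-trig, favored over 5-exo because the proximal alkene carbons C10 and C8 carry methyl groups and tertiary radicals result, and ring C closes by attack of the carbonyl oxygen on the C8 cation to a six-membered oxocarbenium ion. C4 is set by the auxiliary (the chelated s-cis radical is attacked anti to the diphenylmethyl group; this center is erased in step 8), C5 by the chair transition state with the bulky chelated imide equatorial and the E-alkene placing C6 equatorial, C10 and C9 by the chair–chair fold across the E C8=C9 alkene (trans ring fusion, 10β-methyl, 9α-H), and C8 by approach of the tethered oxygen from the α face, anti to the axial C20 methyl, as in the kinetic closure of ambrox-type ethers. The step needs addition of the C2 radical to 10 to outrun its reversible 3-exo closure onto C10 (which would scramble the alkene geometry), secured by Lewis-acid activation of 10 and the low temperature, and it needs ring closure of the C4 radical to outrun addition to a second molecule of 10, secured by the electron-rich intramolecular alkene and a small excess of 10 at high dilution.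

Step 7
Reactants: 11 (4S)-4-(diphenylmethyl)-3-(4-epi-8α,13-epoxy-14,15,18-trinorlabd-12-en-19-oyl)-1,3-oxazolidin-2-one
Product: 12 benzyl 4-epi-8α,13-epoxy-14,15,18-trinorlabd-12-en-19-oate (4α-CO2Bn, 4β-H)
Conditions: BnOLi (from BnOH and n-BuLi), THF, 0 °C
Reagents that add atoms: benzyl alcohol (as lithium benzyloxide), OCc1ccccc1
Why: Lithium benzyloxide attacks the exocyclic imide carbonyl selectively (transesterification of an N-acyl oxazolidinone) and releases auxiliary 7 for reuse; any epimerization at C4 is irrelevant because this center is planarized in step 8.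

Step 8
Reactants: 12 benzyl 4-epi-8α,13-epoxy-14,15,18-trinorlabd-12-en-19-oate
Product: 15 benzyl 8α-hydroxy-13-oxo-14,15-dinorlabdan-19-oate, via lithium enolate 13 (not isolated), via methylated enol ether 14 (not isolated)
Conditions: LDA (LiN(iPr)2), THF, −78 to −20 °C; MeI, DMPU, −78 to 0 °C; then 1 M HCl, THF, rt
Reagents that add atoms: iodomethane, CI; water, O
Why: Ester enolate alkylation: iodomethane should approach the exocyclic C4 enolate from the less hindered α (equatorial) face, anti to the axial C20 methyl, as in the methylation of 4-carboalkoxy-10-methyldecalins, which sets 4α-CH3 (C18) and the axial 4β-carboxylate (C19), and the acidic quench hydrolyzes the cyclic enol ether to the 8α-hydroxy 13-ketone without breaking the C8–O bond.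

Step 9
Reactants: 15 benzyl 8α-hydroxy-13-oxo-14,15-dinorlabdan-19-oate
Product: 16 benzyl 13-oxo-8α-(trimethylsilyloxy)-14,15-dinorlabdan-19-oate
Conditions: N-(trimethylsilyl)imidazole, CH2Cl2, rt
Reagents that add atoms: N-(trimethylsilyl)imidazole, C[Si](C)(C)n1ccnc1
Why: Silyl transfer from N-(trimethylsilyl)imidazole silylates the tertiary alcohol without enolizing the ketone (silyl ether protection), which prevents hemiketal alkoxide formation and O-triflation in step 10.

Step 10
Reactants: 16 benzyl 13-oxo-8α-(trimethylsilyloxy)-14,15-dinorlabdan-19-oate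
Product: 18 benzyl 13-(trifluoromethylsulfonyloxy)-8α-(trimethylsilyloxy)-14,15-dinorlabd-13(16)-en-19-oate, via lithium enolate 17 (not isolated)
Conditions: LDA (LiN(iPr)2), THF, −78 °C; PhNTf2, −78 to 0 °C
Reagents that add atoms: N-phenylbis(trifluoromethanesulfonimide), O=S(=O)(N(c1ccccc1)S(=O)(=O)C(F)(F)F)C(F)(F)F
Why: Kinetic deprotonation of the methyl ketone at the methyl group by the hindered amide base at −78 °C and O-sulfonylation with PhNTf2 (enol triflate formation) should give the terminal enol triflate, the C19 ester having no α-hydrogen.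

Step 11
Reactants: 18 benzyl 13-(trifluoromethylsulfonyloxy)-8α-(trimethylsilyloxy)-14,15-dinorlabd-13(16)-en-19-oate
Product: 19 benzyl 8α-(trimethylsilyloxy)labda-13(16),14-dien-19-oate
Conditions: tributyl(vinyl)stannane, Pd(PPh3)4 (5 mol %), LiCl, THF, 65 °C
Reagents that add atoms: tributyl(vinyl)stannane, C=C[Sn](CCCC)(CCCC)CCCC
Why: Stille cross-coupling of the enol triflate with the vinylstannane forms the C13–C14 bond and completes the 2-substituted buta-1,3-diene under neutral conditions that leave ester and silyl ether intact.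

Step 12
Reactants: 19 benzyl 8α-(trimethylsilyloxy)labda-13(16),14-dien-19-oate
Product: 21 labda-13(16),14-diene-8α,19-diol, via silyl ether alcohol 20 (not isolated)
Conditions: LiAlH4, THF, 0 °C to reflux; aqueous NaOH work-up; then K2CO3 (cat.), MeOH, rt
Reagents that add atoms: none
Why: Hydride reduction of the neopentyl ester (LiAlH4 ester reduction) gives the C19 primary alcohol without touching the unactivated diene, and base-catalyzed methanolysis then removes the labile tertiary trimethylsilyl ether.

Step 13
Reactants: 21 labda-13(16),14-diene-8α,19-diol; 22 (E)-4-acetoxycinnamic acid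
Product: 23 8α-hydroxylabda-13(16),14-dien-19-yl (E)-4-acetoxycinnamate
Conditions: EDC·HCl, DMAP, CH2Cl2, 0 °C to rt
Reagents that add atoms: none
Why: Steglich esterification acylates the primary C19 hydroxyl and leaves the tertiary C8 hydroxyl untouched, and the E geometry of the cinnamate is that of 22.

Step 14
Reactants: 23 8α-hydroxylabda-13(16),14-dien-19-yl (E)-4-acetoxycinnamate
Product: 24 8α-hydroxylabda-13(16),14-dien-19-yl (E)-4-hydroxycinnamate (target)
Conditions: pyrrolidine, CH2Cl2, 0 °C to rt
Reagents that add atoms: none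
Why: Aminolysis of the aryl acetate (the far better leaving group) by pyrrolidine is much faster than attack on the hindered, conjugated neopentyl ester, so chemoselective deacetylation should release the phenol of the target.

**Compound list**

1 | (5E,9E)-6,10,14-trimethylpentadeca-5,9,13-trien-2-one ((E,E)-farnesylacetone) | CC(=O)CC/C=C(\C)CC/C=C(\C)CCC=C(C)C | starting material
2 | (5E,9E)-13-bromo-14-hydroxy-6,10,14-trimethylpentadeca-5,9-dien-2-one (racemic bromohydrin) | CC(=O)CC/C=C(\C)CC/C=C(\C)CCC(Br)C(C)(C)O | intermediate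
3 | (5E,9E)-13,14-epoxy-6,10,14-trimethylpentadeca-5,9-dien-2-one (racemic) | CC(=O)CC/C=C(\C)CC/C=C(\C)CCC1OC1(C)C | intermediate
4 | (4E,8E)-4,8-dimethyl-12-oxotrideca-4,8-dienal | CC(=O)CC/C=C(\C)CC/C=C(\C)CCC=O | intermediate
5 | (4E,8E)-4,8-dimethyl-12-oxotrideca-4,8-dienoic acid | CC(=O)CC/C=C(\C)CC/C=C(\C)CCC(=O)O | intermediate
6 | 1,3-dioxoisoindolin-2-yl (4E,8E)-4,8-dimethyl-12-oxotrideca-4,8-dienoate | CC(=O)CC/C=C(\C)CC/C=C(\C)CCC(=O)ON1C(=O)c2ccccc2C1=O | intermediate
7 | (4S)-4-(diphenylmethyl)-1,3-oxazolidin-2-one | O=C1N[C@@H](C(c2ccccc2)c2ccccc2)CO1 | starting material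
8 | acryloyl chloride | C=CC(=O)Cl | starting material
9 | N-bromomagnesium salt of 7 | O=C1N([Mg]Br)[C@@H](C(c2ccccc2)c2ccccc2)CO1 | intermediate
10 | (4S)-4-(diphenylmethyl)-3-(prop-2-enoyl)-1,3-oxazolidin-2-one | C=CC(=O)N1[C@@H](C(c2ccccc2)c2ccccc2)COC1=O | intermediate
11 | (4S)-4-(diphenylmethyl)-3-(4-epi-8α,13-epoxy-14,15,18-trinorlabd-12-en-19-oyl)-1,3-oxazolidin-2-one (acyl 4α) | CC1=CC[C@@H]2[C@@]3(C)CCC[C@@H](C(=O)N4[C@@H](C(c5ccccc5)c5ccccc5)COC4=O)[C@@H]3CC[C@@]2(C)O1 | intermediate
12 | benzyl 4-epi-8α,13-epoxy-14,15,18-trinorlabd-12-en-19-oate (4α-CO2Bn) | CC1=CC[C@@H]2[C@@]3(C)CCC[C@@H](C(=O)OCc4ccccc4)[C@@H]3CC[C@@]2(C)O1 | intermediate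
13 | lithium ester enolate of 12 (C4=C19) | CC1=CC[C@@H]2[C@@]3(C)CCCC(=C(O[Li])OCc4ccccc4)[C@@H]3CC[C@@]2(C)O1 | intermediate
14 | benzyl 8α,13-epoxy-14,15-dinorlabd-12-en-19-oate (4α-CH3, 4β-CO2Bn) | CC1=CC[C@@H]2[C@@]3(C)CCC[C@](C)(C(=O)OCc4ccccc4)[C@@H]3CC[C@@]2(C)O1 | intermediate
15 | benzyl 8α-hydroxy-13-oxo-14,15-dinorlabdan-19-oate | CC(=O)CC[C@@H]1[C@@]2(C)CCC[C@](C)(C(=O)OCc3ccccc3)[C@@H]2CC[C@@]1(C)O | intermediate
16 | benzyl 13-oxo-8α-(trimethylsilyloxy)-14,15-dinorlabdan-19-oate | CC(=O)CC[C@@H]1[C@@]2(C)CCC[C@](C)(C(=O)OCc3ccccc3)[C@@H]2CC[C@@]1(C)O[Si](C)(C)C | intermediate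
17 | lithium 13(16)-enolate of 16 | C=C(O[Li])CC[C@@H]1[C@@]2(C)CCC[C@](C)(C(=O)OCc3ccccc3)[C@@H]2CC[C@@]1(C)O[Si](C)(C)C | intermediate
18 | benzyl 13-(trifluoromethylsulfonyloxy)-8α-(trimethylsilyloxy)-14,15-dinorlabd-13(16)-en-19-oate | C=C(OS(=O)(=O)C(F)(F)F)CC[C@@H]1[C@@]2(C)CCC[C@](C)(C(=O)OCc3ccccc3)[C@@H]2CC[C@@]1(C)O[Si](C)(C)C | intermediate
19 | benzyl 8α-(trimethylsilyloxy)labda-13(16),14-dien-19-oate | C=CC(=C)CC[C@@H]1[C@@]2(C)CCC[C@](C)(C(=O)OCc3ccccc3)[C@@H]2CC[C@@]1(C)O[Si](C)(C)C | intermediate
20 | 8α-(trimethylsilyloxy)labda-13(16),14-dien-19-ol | C=CC(=C)CC[C@@H]1[C@@]2(C)CCC[C@](C)(CO)[C@@H]2CC[C@@]1(C)O[Si](C)(C)C | intermediate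
21 | labda-13(16),14-diene-8α,19-diol | C=CC(=C)CC[C@@H]1[C@@]2(C)CCC[C@](C)(CO)[C@@H]2CC[C@@]1(C)O | intermediate
22 | (E)-4-acetoxycinnamic acid | CC(=O)Oc1ccc(/C=C/C(=O)O)cc1 | starting material
23 | 8α-hydroxylabda-13(16),14-dien-19-yl (E)-4-acetoxycinnamate | C=CC(=C)CC[C@@H]1[C@@]2(C)CCC[C@](C)(COC(=O)/C=C/c3ccc(OC(C)=O)cc3)[C@@H]2CC[C@@]1(C)O | intermediate
24 | 8α-hydroxylabda-13(16),14-dien-19-yl (E)-4-hydroxycinnamate | C=CC(=C)CC[C@@H]1[C@@]2(C)CCC[C@](C)(COC(=O)/C=C/c3ccc(O)cc3)[C@@H]2CC[C@@]1(C)O | target

**Step count and risks**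

Total step count: 14. Longest linear sequence: 13 steps (steps 1–4 and 6–14; step 5 is a one-step side branch).

Steps most likely to fail:

Step 6 (proposed new method). What may go wrong: chain growth of the acrylimide at the C4 radical in competition with ring closure, erosion of facial control if chelation is incomplete, and proton loss or β-face oxygen capture at the C8 cation. The fallback uses known reaction types only and sets out from acid 5. Oxidative decarboxylation (Pb(OAc)4, Cu(OAc)2, pyridine, benzene, 80 °C) should give the conjugated diene (5E,9E)-6,10-dimethyldodeca-5,9,11-trien-2-one F1. A Lewis-acid-promoted, auxiliary-controlled Diels–Alder reaction (Et2AlCl, CH2Cl2, −78 °C) with the antipodal acrylimide (4R)-4-(diphenylmethyl)-3-(prop-2-enoyl)-1,3-oxazolidin-2-one F2 (made as in step 5 from the commercial (4R)-oxazolidinone) again forms C2–C3 and C4–C5 in one operation. The 1-alkyl terminus should direct the "ortho" orientation and the endo mode places the acyl group cis to the C5 side chain, which is why the antipodal auxiliary is needed; the product is the cyclohexene imide (4R)-4-(diphenylmethyl)-3-({cis-3-methyl-2-[(3E)-3-methyl-7-oxooct-3-en-1-yl]cyclohex-3-en-1-yl}carbonyl)-1,3-oxazolidin-2-one F3. Brønsted-acid biomimetic cyclization (ClSO3H, 2-nitropropane, −78 °C), started at the ring alkene C1=C10 and ended by the ketone oxygen, closes ring B and the dihydropyran to the 4β-acyl imide (4R)-4-(diphenylmethyl)-3-(8α,13-epoxy-14,15,18-trinorlabd-12-en-19-oyl)-1,3-oxazolidin-2-one F4. Lithium benzyloxide then gives benzyl 8α,13-epoxy-14,15,18-trinorlabd-12-en-19-oate F5, the C4 epimer of 12, which is deprotonated to the same enolate; the route is rejoined at 13 in step 8.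

Step 8. What may go wrong: incomplete enolization or slow C-alkylation at the congested C4, returning ester or giving O-alkylation. The fallback sets out from 12: the enolate is trapped with monomeric formaldehyde instead (aldol addition, same α-face approach) to give benzyl 18-hydroxy-8α,13-epoxy-14,15-dinorlabd-12-en-19-oate F6. Appel-type iodination (I2, PPh3, imidazole) gives benzyl 18-iodo-8α,13-epoxy-14,15-dinorlabd-12-en-19-oate F7, and radical reduction (Bu3SnH, AIBN, benzene, 80 °C) should give 14, which is hydrolyzed to 15 as in step 8.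

Step 13. What may go wrong: slow acylation of the axial neopentyl C19 hydroxyl by the conjugated acid, so that the activated acid rearranges to the N-acylurea. The fallback sets out from 21: acylation with the small, unconjugated diethylphosphonoacetic acid (EDC·HCl, DMAP, CH2Cl2) gives 8α-hydroxylabda-13(16),14-dien-19-yl (diethoxyphosphoryl)acetate F8. Horner–Wadsworth–Emmons olefination with 4-acetoxybenzaldehyde (LiCl, DBU, MeCN) then builds the E-cinnamate on the terpenoid and gives 23, rejoining the route before step 14.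

**Further compounds**

F1 | step 6 | (5E,9E)-6,10-dimethyldodeca-5,9,11-trien-2-one | CC(=O)CC/C=C(\C)CC/C=C(\C)C=C
F2 | step 6 | (4R)-4-(diphenylmethyl)-3-(prop-2-enoyl)-1,3-oxazolidin-2-one | C=CC(=O)N1[C@H](C(c2ccccc2)c2ccccc2)COC1=O
F3 | step 6 | (4R)-4-(diphenylmethyl)-3-({cis-3-methyl-2-[(3E)-3-methyl-7-oxooct-3-en-1-yl]cyclohex-3-en-1-yl}carbonyl)-1,3-oxazolidin-2-one (acyl 4β, 5α-H in labdane locants) | CC(=O)CC/C=C(\C)CC[C@@H]1C(C)=CCC[C@@H]1C(=O)N1[C@H](C(c2ccccc2)c2ccccc2)COC1=O
F4 | step 6 | (4R)-4-(diphenylmethyl)-3-(8α,13-epoxy-14,15,18-trinorlabd-12-en-19-oyl)-1,3-oxazolidin-2-one (acyl 4β) | CC1=CC[C@@H]2[C@@]3(C)CCC[C@H](C(=O)N4[C@H](C(c5ccccc5)c5ccccc5)COC4=O)[C@@H]3CC[C@@]2(C)O1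
F5 | step 6 | benzyl 8α,13-epoxy-14,15,18-trinorlabd-12-en-19-oate (4β-CO2Bn, C4 epimer of 12) | CC1=CC[C@@H]2[C@@]3(C)CCC[C@H](C(=O)OCc4ccccc4)[C@@H]3CC[C@@]2(C)O1
F6 | step 8 | benzyl 18-hydroxy-8α,13-epoxy-14,15-dinorlabd-12-en-19-oate | CC1=CC[C@@H]2[C@@]3(C)CCC[C@](CO)(C(=O)OCc4ccccc4)[C@@H]3CC[C@@]2(C)O1
F7 | step 8 | benzyl 18-iodo-8α,13-epoxy-14,15-dinorlabd-12-en-19-oate | CC1=CC[C@@H]2[C@@]3(C)CCC[C@](CI)(C(=O)OCc4ccccc4)[C@@H]3CC[C@@]2(C)O1
F8 | step 13 | 8α-hydroxylabda-13(16),14-dien-19-yl (diethoxyphosphoryl)acetate | C=CC(=C)CC[C@@H]1[C@@]2(C)CCC[C@](C)(COC(=O)CP(=O)(OCC)OCC)[C@@H]2CC[C@@]1(C)O
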